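**Retrosynthetic overview**

1. Numbering: the cyclopentanone is C1 (quaternary, CH3), C2 (C=O), C3, C4 (i-Pr), C5 (C–OH). The seven-membered ring is C5–C6–C7–C8(CH3)=C9–C10(OCOAr)–C1. C1-CH3, C4-i-Pr and C5-OH lie on one face (β) and the C10 oxygen on the other (α), so the hydroazulene is cis-fused.
2. Feature: C1(CH3), C2, C3, C4(i-Pr), C5 and the exocyclic neighbour C10 become the six ring carbons of a p-menthane once the bond C1–C5 is exchanged for C5–C10. C10 is then the carbonyl carbon, C5 the α′ carbon and C4 the stereocentre of (S)-carvone. C5–C10 is the fusion bond of a decalin (ring A: C1-C2-C3-C4-C5-C10; ring B: C5-C6-C7-C8-C9-C10).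
3. Target 23 ⇒ enone diol 16, by C2 alcohol oxidation, desilylation, anisoylation, C5-OH-directed reduction of C10=O and C2-O silylation.
4. 16 ⇒ decalin epoxy diol 14 by a 1,2-shift of C5 from C10 to C1, paid for by the C1–O bond of the α C1/C2 epoxide. Ring A contracts to the cyclopentane and ring B grows to the cycloheptenone in the same event.
5. 14 ⇒ RCM (C8=C9) ⇒ C10-OH-directed epoxidation ⇒ trans-diol 12 ⇒ anti hydrolysis of a C5/C10 β-epoxide ⇒ vinyl addition to α-chloro enone 8 ⇒ alkylation and chlorination of carvotanacetone. Ring order: A (from carvone), B (RCM), then the five- and seven-membered rings together.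

Key step: step 9

Remark: α and β are used for every intermediate as defined above (β is the face of the C4 isopropyl group). In this numbering the target is 1R,4R,5S,10R.

**Step 1**
Reactants: 1 (S)-(+)-carvone
Product: 2 (S)-carvotanacetone
Conditions: H2 (1 atm), RhCl(PPh3)3 (cat.), toluene, rt
Reagents that add atoms: none
Why: Homogeneous hydrogenation with Wilkinson's catalyst saturates the unhindered 1,1-disubstituted isopropenyl alkene much faster than the trisubstituted conjugated C1=C2 bond and does not touch the C4 stereocentre.

**Step 2**
Reactants: 3 3-methylbut-3-en-1-ol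
Product: 4 4-iodo-2-methylbut-1-ene
Conditions: I2, PPh3, imidazole, CH2Cl2, 0 °C → rt
Reagents that add atoms: iodine, II
Why: Appel-type iodination of a primary alcohol runs by SN2 displacement of the oxyphosphonium group and leaves the alkene alone.

**Step 3**
Reactants: 2 (S)-carvotanacetone; 4 4-iodo-2-methylbut-1-ene
Product: 6 5α-(3-methylbut-3-enyl)carvotanacetone (side chain on C5 trans to isopropyl), via lithium dienolate 5 (not isolated)
Conditions: LDA, THF, −78 °C; then 4, DMPU, −78 → 0 °C
Reagents that add atoms: none
Why: Kinetic α′-deprotonation gives the cross-conjugated dienolate, and its SN2 enolate alkylation by the primary iodide occurs at C5 anti to the C4 isopropyl group; the C5 configuration is erased again in step 4, so the epimer ratio is immaterial.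

**Step 4**
Reactants: 6 5α-(3-methylbut-3-enyl)carvotanacetone
Product: 8 5α-chloro-5β-(3-methylbut-3-enyl)carvotanacetone, via lithium dienolate 7 (not isolated)
Conditions: LDA, THF, −78 → −30 °C; then NCS, THF, −78 °C
Reagents that add atoms: N-chlorosuccinimide, O=C1CCC(=O)N1Cl
Why: In this electrophilic α-chlorination of a fully substituted enolate, allylic strain with the C5 side chain turns the C4 isopropyl group pseudoaxial over the β face, so Cl+ should enter from the α face and push the side chain to β.

**Step 5**
Reactants: 8 5α-chloro-5β-(3-methylbut-3-enyl)carvotanacetone; 9 vinylmagnesium bromide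
Product: 10 trans chlorohydrin (C10: OH β and vinyl α; C5: Cl α and side chain β; C1=C2 retained)
Conditions: 9, LaCl3·2LiCl (cat.), THF, −78 → −40 °C; aqueous work-up
Reagents that add atoms: none
Why: In this lanthanide-assisted 1,2-addition of a Grignard reagent to an enone, the β face of the C10 carbonyl is closed either by the axial β side chain on C5 or, in the flipped ring, by the axial isopropyl group, so vinyl should enter along the axial α trajectory that carvone-type enones prefer anyway and place the C10 oxygen β, trans to chlorine.

**Step 6**
Reactants: 10 trans chlorohydrin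
Product: 12 triene trans-diol (C5: OH β and side chain α; C10: OH α and vinyl β), via bis-allylic β-epoxide 11 (not isolated)
Conditions: KH, THF, 0 °C; then aq. citrate–phosphate buffer (pH 4), THF, 0 °C
Reagents that add atoms: water, O
Why: Williamson-type closure of the trans chlorohydrin through its diaxial conformer inverts C5 and gives the C5/C10 β-epoxide, whose acid-catalysed hydrolysis opens the doubly allylic tertiary C10–O bond by backside attack of water (trans-diaxial Fürst–Plattner opening), setting C10-OH α and leaving C5-OH β, an arrangement that carbonyl addition next to an axial C5 oxygen would not deliver.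

**Step 7**
Reactants: 12 triene trans-diol
Product: 13 monocyclic epoxy diol (C1/C2 epoxide α and cis to C10-OH; vinyl and side-chain alkenes intact)
Conditions: VO(acac)2 (cat.), t-BuOOH, 2,6-lutidine (cat.), CH2Cl2, 0 °C
Reagents that add atoms: tert-butyl hydroperoxide, CC(C)(C)OO
Why: In this vanadium-catalysed hydroxyl-directed epoxidation the pseudoaxial allylic C10-OH delivers oxygen to the α face of the trisubstituted C1=C2 bond far faster than to the monosubstituted vinyl group or the remote 1,1-disubstituted alkene, which is why the epoxide is installed before ring B brings in a second trisubstituted allylic alkene.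

**Step 8**
Reactants: 13 monocyclic epoxy diol
Product: 14 trans-fused decalin epoxy diol (C5-OH β, C10-OH α, C1/C2 epoxide α, C8=C9)
Conditions: Hoveyda–Grubbs II (cat.), CH2Cl2 (high dilution), 40 °C
Reagents that add atoms: none
Why: Ring-closing metathesis of the vinyl group and the 1,1-disubstituted alkene, both equatorial on the adjacent carbons C10 and C5, forms the trisubstituted C8=C9 bond of a six-membered ring under neutral conditions that spare the epoxy alcohol; the trans fusion is already fixed by the diol.

**Step 9**
Reactants: 14 trans-fused decalin epoxy diol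
Product: 16 cis-fused hydroazulene enone diol (C10 ketone conjugated with C8=C9, C2-OH α, C5-OH β, C1-CH3 β), via bis(dimethylaluminium) alkoxide 15 (not isolated)
Conditions: Me3Al (3 equiv), CH2Cl2, −78 → 0 °C; aq. Rochelle salt
Reagents that add atoms: none
Why: Me3Al first converts both tertiary hydroxyls into aluminium alkoxides; the aluminium on the α C10 oxygen reaches the cis epoxide oxygen and loosens the tertiary C1–O bond, and C5 shifts from C10 to C1 while the C10–O–Al unit collapses to the carbonyl, which is a semipinacol rearrangement of a 2,3-epoxy alcohol with migration of a ring carbon, the type known from ring contractions of 2,3-epoxycyclohexanols and from decalin-to-hydroazulene shifts. The single 1,2-shift closes the cyclopentane C1–C2–C3–C4–C5 by contraction of ring A (new bond C1–C5, C10 extruded) and closes the cycloheptenone C1–C10–C9–C8–C7–C6–C5 by expansion of ring B (C1 inserted between C10 and C5). The only new stereocentre, quaternary C1, is set by inversion: C5 arrives on the β face opposite the departing α oxygen, so CH3 stays β and C10 ends α, and together with retention at the migrating C5 (OH β, C6 α) this gives the cis fusion, while C2 and C4 are untouched. The step needs C5 to migrate in preference to the vinylic C9, to H-2 and to C3. In the epoxide half-chair C9 is actually the better aligned group (roughly 155° to C1–O against roughly 85° for C10–C5), so the selectivity rests on the trans fusion and not on antiperiplanarity: a C9 shift would bind C9 to the β face of C1 while C6 stays on the α face of C5 and give a trans-bridged (in,out) bicyclo[4.3.1]decenone, whereas, as C1 flattens and ring A relaxes towards a chair, equatorial C9 drops into the nodal plane of the C1 orbital and the C10–C5 bond overlaps with its β lobe. The aluminium alkoxide makes the C10 oxygen a better donor than the oxygen on C2 (against hydride or C3 shift), prevents ionisation of the allylic C10–O bond, and the product is a conjugated enone held as a six-membered aluminium aldolate chelate.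

**Step 10**
Reactants: 16 hydroazulene enone diol
Product: 17 C2 triethylsilyl ether of 16
Conditions: TESCl, imidazole, DMAP (cat.), CH2Cl2, 0 °C → rt
Reagents that add atoms: chlorotriethylsilane, CC[Si](Cl)(CC)CC
Why: Silyl ether formation distinguishes the secondary C2-OH from the tertiary C5-OH on steric grounds and masks the hydroxyl that could otherwise steer hydride to the α face of C10 or be acylated.

**Step 11**
Reactants: 17 C2 triethylsilyl ether
Product: 19 C10 α-allylic alcohol (C10-H β, 1,3-anti to C5-OH), via alkoxydiacetoxyborohydride 18 (not isolated)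
Conditions: Me4NBH(OAc)3, MeCN/AcOH, −30 °C
Reagents that add atoms: none
Why: In this Evans–Saksena hydroxyl-directed reduction, exchange of one acetate for the C5-OH ties boron to the β face, and its hydride is handed to the β face of the C10 carbonyl through a six-membered transition state, giving the 1,3-anti alcohol by 1,2-reduction; the convex β face of the cis-fused bicycle is also the one open to external hydride.

**Step 12**
Reactants: 19 C10 α-allylic alcohol; 20 4-methoxybenzoyl chloride
Product: 21 C10 4-methoxybenzoate C2 triethylsilyl ether
Conditions: 20, Et3N, DMAP (cat.), CH2Cl2, 0 → 40 °C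
Reagents that add atoms: none
Why: DMAP-catalysed acyl transfer esterifies the secondary allylic C10-OH with retention, while the tertiary C5-OH is too hindered to react.

**Step 13**
Reactants: 21 C10 4-methoxybenzoate C2 triethylsilyl ether
Product: 22 C10 4-methoxybenzoate with free C2-OH and C5-OH
Conditions: HF·pyridine, pyridine/THF, 0 °C
Reagents that add atoms: none
Why: Fluoride-mediated desilylation in a buffered, weakly acidic medium frees C2-OH without forming an alkoxide, which avoids 1,3-acyl migration from the C10 oxygen to the syn C2 oxygen.

**Step 14**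
Reactants: 22 C10 4-methoxybenzoate with free C2-OH and C5-OH
Product: 23 CNP0246512.1 (target)
Conditions: Dess–Martin periodinane, CH2Cl2, 0 °C → rt
Reagents that add atoms: none
Why: Dess–Martin oxidation converts the only secondary alcohol into the C2 ketone under near-neutral conditions that leave the tertiary β-hydroxy group, the allylic ester and the quaternary, non-epimerisable C1 unchanged.

**Compound list**

1 | (S)-(+)-carvone | CC1=CC[C@@H](CC1=O)C(C)=C | starting material
2 | (S)-carvotanacetone, (5S)-2-methyl-5-(propan-2-yl)cyclohex-2-en-1-one | CC1=CC[C@H](C(C)C)CC1=O | intermediate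
3 | 3-methylbut-3-en-1-ol | CC(=C)CCO | starting material
4 | 4-iodo-2-methylbut-1-ene | CC(=C)CCI | intermediate
5 | lithium C5=C10 dienolate of 2 | CC1=CC[C@H](C(C)C)C=C1O[Li] | intermediate
6 | (5R,6R)-2-methyl-6-(3-methylbut-3-en-1-yl)-5-(propan-2-yl)cyclohex-2-en-1-one | CC1=CC[C@H](C(C)C)[C@@H](CCC(C)=C)C1=O | intermediate
7 | lithium C5=C10 dienolate of 6 | CC1=CC[C@H](C(C)C)C(CCC(C)=C)=C1O[Li] | intermediate
8 | (5R,6R)-6-chloro-2-methyl-6-(3-methylbut-3-en-1-yl)-5-(propan-2-yl)cyclohex-2-en-1-one | CC1=CC[C@H](C(C)C)[C@](Cl)(CCC(C)=C)C1=O | intermediate
9 | vinylmagnesium bromide | C=C[Mg]Br | starting material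
10 | (1R,5R,6R)-6-chloro-1-ethenyl-2-methyl-6-(3-methylbut-3-en-1-yl)-5-(propan-2-yl)cyclohex-2-en-1-ol | CC1=CC[C@H](C(C)C)[C@](Cl)(CCC(C)=C)[C@@]1(O)C=C | intermediate
11 | C5/C10 β-epoxide carrying vinyl on C10 and the side chain on C5 (both α) | CC1=CC[C@H](C(C)C)[C@]2(CCC(C)=C)O[C@]12C=C | intermediate
12 | triene trans-diol (C5-OH β, C10-OH α) | CC1=CC[C@H](C(C)C)[C@@](O)(CCC(C)=C)[C@]1(O)C=C | intermediate
13 | monocyclic epoxy diol (C1/C2 epoxide α) | C[C@]12O[C@H]1C[C@H](C(C)C)[C@@](O)(CCC(C)=C)[C@]2(O)C=C | intermediate
14 | trans-fused decalin epoxy diol | C[C@]12O[C@H]1C[C@H](C(C)C)[C@@]3(O)CCC(C)=C[C@]23O | intermediate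
15 | bis(dimethylaluminium) alkoxide of 14 | C[C@]12O[C@H]1C[C@H](C(C)C)[C@@]3(O[Al](C)C)CCC(C)=C[C@]23O[Al](C)C | intermediate
16 | cis-fused hydroazulene enone diol | O=C2C=C(C)CC[C@]3(O)[C@@H](C(C)C)C[C@H](O)[C@]23C | intermediate
17 | C2 triethylsilyl ether of 16 | O=C2C=C(C)CC[C@]3(O)[C@@H](C(C)C)C[C@H](O[Si](CC)(CC)CC)[C@]23C | intermediate
18 | tetramethylammonium C5-alkoxydiacetoxyborohydride of 17 | O=C2C=C(C)CC[C@]3(O[BH-](OC(C)=O)OC(C)=O)[C@@H](C(C)C)C[C@H](O[Si](CC)(CC)CC)[C@]23C.C[N+](C)(C)C | intermediate
19 | C10 α-allylic alcohol, C2 triethylsilyl ether | O[C@@H]2C=C(C)CC[C@]3(O)[C@@H](C(C)C)C[C@H](O[Si](CC)(CC)CC)[C@]23C | intermediate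
20 | 4-methoxybenzoyl chloride | COc1ccc(C(Cl)=O)cc1 | starting material
21 | C10 4-methoxybenzoate, C2 triethylsilyl ether | COc1ccc(C(=O)O[C@@H]2C=C(C)CC[C@]3(O)[C@@H](C(C)C)C[C@H](O[Si](CC)(CC)CC)[C@]23C)cc1 | intermediate
22 | C10 4-methoxybenzoate, C2 and C5 hydroxyls free | COc1ccc(C(=O)O[C@@H]2C=C(C)CC[C@]3(O)[C@@H](C(C)C)C[C@H](O)[C@]23C)cc1 | intermediate
23 | CNP0246512.1 | COc1ccc(C(=O)O[C@@H]2C=C(C)CC[C@]3(O)[C@@H](C(C)C)CC(=O)[C@]23C)cc1 | target

**Step count**

Total step count: 14.
Longest linear sequence: 13 steps from (S)-carvone (steps 1 and 3–14). Step 2 is a one-step side branch.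

**Steps most likely to fail**

**Step 9 (key step).**
- The ring carbon C5 starts poorly aligned with the breaking C1–O bond. Competing processes are hydride or C3 shift from C2, participation of the C8=C9 π bond, methyl transfer from aluminium to C1, and cleavage of C5–C10 without re-closure.
- The fallback sets out from 14 and forms the same C1–C5 bond in two separate events.
- Criegee glycol cleavage with Pb(OAc)4 in pyridine/benzene should cut C5–C10 and give the ten-membered (Z)-epoxy enedione F1. The non-cyclic mechanism tolerates the trans-diaxial diol, though slowly.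
- SmI2 (THF, −78 °C) should then open the α,β-epoxy ketone reductively at C1–O. This gives a samarium(III) enolate C10(O–Sm)=C1, which adds across the ring to the C5 ketone (transannular aldol).
- Chelation through the C2 and C10 oxygens should favour the cis-fused aldol. The facial selectivity relative to C4 would have to be established.
- The sequence rejoins the route at 16.

**Step 6.**
- Water may be captured at the ends of the delocalised cation (C2 or the vinyl CH2). The bis-allylic alcohol may re-ionise, and facial selectivity may erode.
- The fallback sets out from 10, closes it to 11 with KH as before, and then avoids any cation.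
- Sodium phenylselenide (from (PhSe)2 and NaBH4 in EtOH) should attack the unhindered vinyl terminus in an SN2′ sense. This gives the dienyl allylic selenide F2, drawn with CH2Se anti to C5; both alkene isomers converge.
- Oxidation (H2O2, pyridine, −20 → 0 °C) triggers the [2,3]-sigmatropic shift of the allylic selenoxide. The shift places oxygen on C10 from the α face, anti to the axial C5-OH, and regenerates the vinyl group.
- The sequence rejoins the route at 12.

**Step 5.**
- Halophilic attack on the tertiary chloride may reduce the substrate to the enolate. Conjugate addition, or entry from the β face to a cis chlorohydrin that cannot close, may also compete.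
- The fallback sets out from 8 and uses a slimmer, less reducing C2 nucleophile at a higher oxidation level.
- Ethynylmagnesium bromide with LaCl3·2LiCl should give the ethynyl chlorohydrin F3.
- KH closes it to the ethynyl epoxide F4.
- Buffered hydrolysis gives the ethynyl trans-diol F5. In this hydrolysis the propargylic position offers one less allylic escape route.
- Lindlar semihydrogenation of the terminal alkyne rejoins the route at 12.

**Further compounds**

F1 | step 9 | (Z)-configured ten-membered C1/C2-epoxy C5,C10-dione (C5–C10 bond of 14 cleaved) | C[C@]12O[C@H]1C[C@H](C(C)C)C(=O)CC/C(C)=C\C2=O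
F2 | step 6 | C5-hydroxy C9=C10/C1=C2 dienyl phenyl selenide | CC1=CC[C@H](C(C)C)[C@@](O)(CCC(C)=C)/C1=C/C[Se]c1ccccc1
F3 | step 5 | ethynyl chlorohydrin (C10: OH β, ethynyl α; C5: Cl α) | CC1=CC[C@H](C(C)C)[C@](Cl)(CCC(C)=C)[C@@]1(O)C#C
F4 | step 5 | ethynyl C5/C10 β-epoxide | CC1=CC[C@H](C(C)C)[C@]2(CCC(C)=C)O[C@]12C#C
F5 | step 5 | ethynyl trans-diol (C5-OH β, C10-OH α) | CC1=CC[C@H](C(C)C)[C@@](O)(CCC(C)=C)[C@]1(O)C#C
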